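The earlier runs and the new flask come from a simulation with constants of no real substance, noise included.

Count the chains.

| flask | D | E | remark | time |
|---|---|---|---|---|
| alder | 0.10 M | 0.27 mM | run made earlier |  |
| Tuesday's | 0.10 M | 0.18 mM |  | 10 d |
| Wednesday's | 0.30 M | 0.18 mM |  | 10 d |

- alder (time / d: L / %, D / %): 0.625: 16.7, 82.4; 1.25: 31.6, 67.9; 1.67: 39.7, 59.4; 2.50: 52.6, 46.6; 3.00: 58.8, 40.3; 4.00: 69.0, 30.5

(standard deviation of a reading: 0.3 percentage points)

- the average divides the monomer in chains by the number of chains, living and dead together; two radicals that join make one chain
- steps under discussion: E -> 2 X; D + X -> Q + L; D + Q -> L + Q; 2 Q -> Z; D -> J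
- the earlier runs do not show the number of chains; that part of a forecast is a guess
- no earlier run changes the charge of E; that part of a forecast is a guess

1. which of the two ends with the longer chains by the average number of monomer units in a chain (living and dead chains, two that joined counted as one) ("neither" if they lie within 10%) (Tuesday's / Wednesday's / neither)
2. average number of monomer units in a chain (living and dead chains, two that joined counted as one) at the end, Tuesday's
3. average number of monomer units in a chain (living and dead chains, two that joined counted as one) at the end, Wednesday's

In the alder run D falls as a pseudo-first-order species. Its mean specific rate, −ln(cD/cD at the start) divided by the time, reads 0.310 d⁻¹ at 0.625 d and sags to 0.297 d⁻¹ at 4.00 d. If this rate follows the root of cE, the sag between these two times gives the decay constant of E read from the rate, 0.0493 d⁻¹. It is a loose reading: each D carries a scatter of 0.3 percentage points.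

Tuesday's has less E than the alder run, so its specific rate starts at 0.255 d⁻¹. The decay of E multiplies that rate by 0.782 by 10 d, and the falling cD slows the rate in mol per litre without touching the specific rate. The accumulated exponent is 2.26, so this reckoning has 89.6% of D reacted in either flask. Each E broken gives two X; if each X starts a Q and two Q join, that is one chain, and this efficiency is a guess. That makes 0.0700 mM of chains, and lengths of 1280 for Tuesday's and 3840 for Wednesday's.

The forecast, with “chains ≈ E consumed, assuming full efficiency (a guess)”, reads the sag as 0.06 per day and counts 0.08 mM of chains. It names Wednesday's, with 1150 for Tuesday's and 3450 for Wednesday's, which stand lower than this reckoning.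

The flasks give 1480 for Tuesday's and 4430 for Wednesday's, so Wednesday's has the longer chains, as forecast.

    E → 2 X (k = 0.00170 h⁻¹)
    D + X → Q + L (k = 84000 M⁻¹ s⁻¹)
    D + Q → L + Q, rate k3*[Q]*[D] (k = 9.20 × 10⁶ M⁻¹ h⁻¹)
    2 Q → Z (k = 6.60 × 10⁷ M⁻¹ s⁻¹)
    D → J (k = 9.20 × 10⁻⁵ h⁻¹)

Tuesday's holds L at 89.1% and Z at 6.03 × 10⁻⁵ M, against the reckoned 89.6% of D reacted and 0.0700 mM of chains, and the reckoned 1280 stands at 0.865 of the flask's length. The same 0.0493 d⁻¹ carried to Wednesday's flask read at 2.5 d leaves 53.9% of D and gives 0.0209 mM of chains, hence a length of 6630, which is 0.846 of the simulated value. At 2.5 d Wednesday's flask holds 54% of its D, and its chains average 7840.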